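The benzene ring of the coumarin is disconnected at C8–C8a (and, earlier, C4a–C5): C5–C8 come from a cyclobutenone carried by the pyranone carbon that becomes C4a. The key step exploits the vicinal C7–O/C8–O pair beside ring-fusion carbon C8a: on heating, a 2-alkoxy-4-(2-oxopyran-5-yl)cyclobut-2-enone opens to a vinylketene that closes onto pyranone C6 and aromatises, building the benzene ring and delivering C7–O already alkylated and C8–OH free. The precursor, bearing the silyl-protected epoxy side chain as its enol ether, is made from a symmetric squarate diester (regiochemistry fixed by symmetry), a 5-stannyl-2-pyranone and a Sharpless-derived epoxy alcohol.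

Key step: step 12

Remark: the target is read as (2′R,3′R,5′R) with a trans (E-derived) epoxide. "Q" denotes the side-chain group [(2R,3R)-3-[(2R)-2-(tert-butyldimethylsilyloxy)-4-methylpent-3-en-1-yl]-3-methyloxiran-2-yl]methyl, bonded through its CH2; the C5′ hydroxyl is carried as the tert-butyldimethylsilyl ether so that it survives Me3Al and the mildly acidic step 7.
Remark: step 6 attaches two equivalents of epoxy alcohol 8 so that the two ring carbonyls stay equivalent; the equivalent released in step 7 is recovered and re-used.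

Step 1
Reactants: 1 3-methylbut-2-enal; 2 allenylboronic acid pinacol ester
Product: 3 (R)-6-methylhept-5-en-1-yn-4-ol
Conditions: (R)-TRIP phosphoric acid [(R)-3,3′-bis(2,4,6-triisopropylphenyl)-1,1′-binaphthyl-2,2′-diyl hydrogen phosphate] (5 mol%), 4 Å MS, toluene, 0 °C; aq. NaHCO3
Reagents that add atoms: none
Why: Chiral-phosphoric-acid-catalysed propargylboration, in which the allenylboronate adds through its γ-carbon in a closed six-membered transition state held by the acid; the (R)-acid is expected to expose the Re face of the aldehyde, which sets C5′ as (R).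

Step 2
Reactants: 3 (R)-6-methylhept-5-en-1-yn-4-ol
Product: 4 (R)-tert-butyldimethyl[(6-methylhept-5-en-1-yn-4-yl)oxy]silane
Conditions: t-BuMe2SiCl, imidazole, DMF, rt
Reagents that add atoms: tert-butyldimethylsilyl chloride, CC(C)(C)[Si](C)(C)Cl
Why: Standard silylation of a secondary alcohol, giving an ether robust enough for Me3Al, the acidic transposition of step 7 and the thermolysis.

Step 3
Reactants: 4 (R)-tert-butyldimethyl[(6-methylhept-5-en-1-yn-4-yl)oxy]silane
Product: 7 (2E,5R)-5-(tert-butyldimethylsilyloxy)-3,7-dimethylocta-2,6-dien-1-ol, via alkenylalane 5 (not isolated), via lithium aluminate 6 (not isolated)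
Conditions: Me3Al, Cp2ZrCl2 (25 mol%), CH2Cl2, 0 °C to rt; then n-BuLi, THF, −78 °C; (CH2O)n, −78 °C to rt
Reagents that add atoms: trimethylaluminium, C[Al](C)C; formaldehyde (as paraformaldehyde), C=O
Why: Negishi zirconium-catalysed carboalumination adds methyl and aluminium syn across the terminal alkyne with the metal on the terminal carbon, and the derived aluminate is hydroxymethylated with retention, which fixes the E geometry of the trisubstituted alkene.

Step 4
Reactants: 7 (2E,5R)-5-(tert-butyldimethylsilyloxy)-3,7-dimethylocta-2,6-dien-1-ol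
Product: 8 [(2R,3R)-3-[(2R)-2-(tert-butyldimethylsilyloxy)-4-methylpent-3-en-1-yl]-3-methyloxiran-2-yl]methanol (Q–OH)
Conditions: Ti(OiPr)4 (10 mol%), D-(−)-diethyl tartrate (12 mol%), t-BuOOH, 4 Å MS, CH2Cl2, −20 °C
Reagents that add atoms: tert-butyl hydroperoxide, CC(C)(C)OO
Why: Sharpless asymmetric epoxidation, in which the titanium tartrate bound to the allylic hydroxyl delivers oxygen to one face of the 2,3-alkene only; D-(−)-tartrate on an (E)-3-methylalk-2-en-1-ol gives the (2R,3R) epoxide under reagent control, and the 6,7-alkene, which has no free hydroxyl, is not touched.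

Step 5
Reactants: 9 squaric acid
Product: 10 3,4-dichlorocyclobut-3-ene-1,2-dione
Conditions: (COCl)2, DMF (cat.), CH2Cl2, reflux
Reagents that add atoms: oxalyl chloride, O=C(Cl)C(=O)Cl
Why: Vilsmeier-type chlorination of the two vinylogous acid hydroxyls, the standard preparation of this dichloride.

Step 6
Reactants: 10 3,4-dichlorocyclobut-3-ene-1,2-dione; 8 epoxy alcohol Q–OH (2.1 equiv)
Product: 12 3,4-bis(Q-oxy)cyclobut-3-ene-1,2-dione, via ester chloride 11 (not isolated)
Conditions: 2,6-lutidine, CH2Cl2, −40 to 0 °C
Reagents that add atoms: none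
Why: Addition–elimination of the neutral primary alcohol at the two vinylogous acid chloride carbons with a hindered base taking up HCl, so that no alkoxide capable of Payne rearrangement is formed.

Step 7
Reactants: 12 3,4-bis(Q-oxy)cyclobut-3-ene-1,2-dione
Product: 14 4-hydroxy-2-(Q-oxy)cyclobut-2-en-1-one (both configurations at the ring CH), via diol 13 (not isolated)
Conditions: i-Bu2AlH (2.4 equiv), CH2Cl2, −78 to −40 °C; aq. potassium sodium tartrate; then PPTS (5 mol%), THF–H2O, 0 °C
Reagents that add atoms: water, O
Why: 1,2-Reduction of both carbonyls followed by a Stork–Danheiser-type hydrolytic transposition, in which ionisation of either allylic hydroxyl gives an alkoxy-stabilised cyclobutenyl cation that water turns into the ketone with release of one Q–OH; because diol 13 is symmetric both ionisations give the same 2-alkoxy-4-hydroxy enone, and the new carbonyl slows a second ionisation.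

Step 8
Reactants: 14 4-hydroxy-2-(Q-oxy)cyclobut-2-en-1-one
Product: 15 4-chloro-2-(Q-oxy)cyclobut-2-en-1-one (both configurations at the ring CH)
Conditions: 1-chloro-N,N,2-trimethylprop-1-en-1-amine, CH2Cl2, 0 °C; used crude
Reagents that add atoms: 1-chloro-N,N,2-trimethylprop-1-en-1-amine, CC(C)=C(Cl)N(C)C
Why: Neutral conversion of the α-ketol into the chloride through an imidate formed with the α-chloro enamine, which avoids acid that could open the epoxide; the configuration at the ring CH is irrelevant because it is lost in step 12.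

Step 9
Reactants: 16 coumalic acid (2-oxo-2H-pyran-5-carboxylic acid)
Product: 17 5-bromo-2H-pyran-2-one
Conditions: NBS (1.1 equiv), LiOAc, MeCN–H2O, rt
Reagents that add atoms: N-bromosuccinimide, O=C1CCC(=O)N1Br
Why: Hunsdiecker-type bromodecarboxylation in which the C5 carboxylate is replaced ipso by bromine, with the amount of NBS limited to keep further bromination at C3 low.

Step 10
Reactants: 17 5-bromo-2H-pyran-2-one
Product: 18 5-(trimethylstannyl)-2H-pyran-2-one
Conditions: Me3SnSnMe3, Pd(PPh3)4 (5 mol%), dioxane, 80 °C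
Reagents that add atoms: hexamethylditin, C[Sn](C)(C)[Sn](C)(C)C
Why: Palladium-catalysed stannylation of a heteroaryl bromide (oxidative addition, Sn–Sn transmetalation, reductive elimination), which the lactone tolerates.

Step 11
Reactants: 15 4-chloro-2-(Q-oxy)cyclobut-2-en-1-one; 18 5-(trimethylstannyl)-2H-pyran-2-one
Product: 19 2-(Q-oxy)-4-(2-oxo-2H-pyran-5-yl)cyclobut-2-en-1-one (both configurations at the ring CH)
Conditions: PdCl2(PhCN)2 (5 mol%), tri(2-furyl)phosphine (10 mol%), dioxane, 40 °C; chromatography below rt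
Reagents that add atoms: none
Why: Stille coupling of a 4-chlorocyclobutenone, in which oxidative addition gives an oxocyclobutenyl palladium species and the pyranonyl group transferred from tin is joined at the unsubstituted CH terminus; 40 °C should lie below the temperature at which the four-membered ring opens.

Step 12
Reactants: 19 2-(Q-oxy)-4-(2-oxo-2H-pyran-5-yl)cyclobut-2-en-1-one
Product: 22 8-hydroxy-7-(Q-oxy)-2H-chromen-2-one, via vinylketene 20 (not isolated), via dienone 21 (not isolated)
Conditions: toluene (0.01 M), 105 °C, argon, dark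
Reagents that add atoms: none
Why: Heat breaks the C(=O)–CH(pyranonyl) bond of the cyclobutenone in a conrotatory four-electron opening that is reversible; ketene 20, the geometry that holds the ketene carbon (future C8) next to C6 of the pyranone (future C8a), closes in a six-electron electrocyclisation that forms the C8–C8a bond, and the C8a hydrogen of dienone 21 then shifts to oxygen to give the phenol. The closest known reaction type is the vinylketene-based benzannulation of 4-aryl- and 4-hetarylcyclobut-2-enones to phenols. The benzene ring is closed by a thermal disrotatory 6π electrocyclisation across the C5=C6 bond of the pyranone, and no stereocentre remains because the only new sp3 centre (C8a in 21) is aromatised. The selectivity needed is closure at the oxygen-bearing C6 and not at C4: in the 2-pyranone only C5=C6 is a double bond in conjugation with the dienylketene, and closure at C4 would end in a non-aromatic ortho-quinoid isochromenone. Because the enol-ether oxygen ends on C7 and the ketene oxygen on C8 as the free hydroxyl, the two phenolic positions need no later distinction, and high dilution keeps the ketene from acylating the product phenol.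

Step 13
Reactants: 22 8-hydroxy-7-(Q-oxy)-2H-chromen-2-one
Product: 23 8-methoxy-7-(Q-oxy)-2H-chromen-2-one
Conditions: MeI, K2CO3, acetone, rt
Reagents that add atoms: iodomethane, CI
Why: Williamson methylation of the only free phenol under mild carbonate conditions that leave the lactone, the epoxide and the silyl ether untouched.

Step 14
Reactants: 23 8-methoxy-7-(Q-oxy)-2H-chromen-2-one
Product: 24 7-{[(2R,3R)-3-[(2R)-2-hydroxy-4-methylpent-3-en-1-yl]-3-methyloxiran-2-yl]methoxy}-8-methoxy-2H-chromen-2-one (target)
Conditions: n-Bu4NF, AcOH, THF, 0 °C to rt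
Reagents that add atoms: none
Why: Fluoride cleavage of the silyl ether driven by the Si–F bond, buffered with acetic acid so that neither the lactone nor the epoxide is attacked and the three stereocentres stay as set in steps 1 and 4.

Compound list
1 | 3-methylbut-2-enal | CC(C)=CC=O | starting material
2 | allenylboronic acid pinacol ester | C=C=CB1OC(C)(C)C(C)(C)O1 | starting material
3 | (R)-6-methylhept-5-en-1-yn-4-ol | C#CC[C@@H](O)C=C(C)C | intermediate
4 | (R)-tert-butyldimethyl[(6-methylhept-5-en-1-yn-4-yl)oxy]silane | C#CC[C@@H](O[Si](C)(C)C(C)(C)C)C=C(C)C | intermediate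
5 | [(1E,4R)-4-(tert-butyldimethylsilyloxy)-2,6-dimethylhepta-1,5-dien-1-yl]dimethylalane | C[Al](C)/C=C(\C)C[C@@H](O[Si](C)(C)C(C)(C)C)C=C(C)C | intermediate (not isolated)
6 | lithium butyl[(1E,4R)-4-(tert-butyldimethylsilyloxy)-2,6-dimethylhepta-1,5-dien-1-yl]dimethylaluminate | [Li+].CCCC[Al-](C)(C)/C=C(\C)C[C@@H](O[Si](C)(C)C(C)(C)C)C=C(C)C | intermediate (not isolated)
7 | (2E,5R)-5-(tert-butyldimethylsilyloxy)-3,7-dimethylocta-2,6-dien-1-ol | OC/C=C(\C)C[C@@H](O[Si](C)(C)C(C)(C)C)C=C(C)C | intermediate
8 | [(2R,3R)-3-[(2R)-2-(tert-butyldimethylsilyloxy)-4-methylpent-3-en-1-yl]-3-methyloxiran-2-yl]methanol (Q–OH) | OC[C@H]1O[C@]1(C)C[C@@H](O[Si](C)(C)C(C)(C)C)C=C(C)C | intermediate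
9 | squaric acid | OC1=C(O)C(=O)C1=O | starting material
10 | 3,4-dichlorocyclobut-3-ene-1,2-dione | ClC1=C(Cl)C(=O)C1=O | intermediate
11 | 3-chloro-4-(Q-oxy)cyclobut-3-ene-1,2-dione | O=C1C(=O)C(OC[C@H]2O[C@]2(C)C[C@@H](O[Si](C)(C)C(C)(C)C)C=C(C)C)=C1Cl | intermediate (not isolated)
12 | 3,4-bis(Q-oxy)cyclobut-3-ene-1,2-dione | O=C1C(=O)C(OC[C@H]2O[C@]2(C)C[C@@H](O[Si](C)(C)C(C)(C)C)C=C(C)C)=C1OC[C@H]3O[C@]3(C)C[C@@H](O[Si](C)(C)C(C)(C)C)C=C(C)C | intermediate
13 | 3,4-bis(Q-oxy)cyclobut-3-ene-1,2-diol (cis and trans) | OC1C(O)C(OC[C@H]2O[C@]2(C)C[C@@H](O[Si](C)(C)C(C)(C)C)C=C(C)C)=C1OC[C@H]3O[C@]3(C)C[C@@H](O[Si](C)(C)C(C)(C)C)C=C(C)C | intermediate (not isolated)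
14 | 4-hydroxy-2-(Q-oxy)cyclobut-2-en-1-one | O=C1C(OC[C@H]2O[C@]2(C)C[C@@H](O[Si](C)(C)C(C)(C)C)C=C(C)C)=CC1O | intermediate
15 | 4-chloro-2-(Q-oxy)cyclobut-2-en-1-one | O=C1C(OC[C@H]2O[C@]2(C)C[C@@H](O[Si](C)(C)C(C)(C)C)C=C(C)C)=CC1Cl | intermediate
16 | coumalic acid | O=C(O)c1ccc(=O)oc1 | starting material
17 | 5-bromo-2H-pyran-2-one | Brc1ccc(=O)oc1 | intermediate
18 | 5-(trimethylstannyl)-2H-pyran-2-one | C[Sn](C)(C)c1ccc(=O)oc1 | intermediate
19 | 2-(Q-oxy)-4-(2-oxo-2H-pyran-5-yl)cyclobut-2-en-1-one | O=C1C(OC[C@H]2O[C@]2(C)C[C@@H](O[Si](C)(C)C(C)(C)C)C=C(C)C)=CC1c1ccc(=O)oc1 | intermediate (key-step precursor)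
20 | (3Z)-2-(Q-oxy)-4-(2-oxo-2H-pyran-5-yl)buta-1,3-dien-1-one | O=C=C(OC[C@H]1O[C@]1(C)C[C@@H](O[Si](C)(C)C(C)(C)C)C=C(C)C)/C=C\c1ccc(=O)oc1 | intermediate (not isolated)
21 | 7-(Q-oxy)-8aH-chromene-2,8-dione | O=C1C(OC[C@H]3O[C@]3(C)C[C@@H](O[Si](C)(C)C(C)(C)C)C=C(C)C)=CC=C2C=CC(=O)OC12 | intermediate (not isolated)
22 | 8-hydroxy-7-(Q-oxy)-2H-chromen-2-one | Oc1c(OC[C@H]2O[C@]2(C)C[C@@H](O[Si](C)(C)C(C)(C)C)C=C(C)C)ccc2ccc(=O)oc12 | intermediate (key-step product)
23 | 8-methoxy-7-(Q-oxy)-2H-chromen-2-one | COc1c(OC[C@H]2O[C@]2(C)C[C@@H](O[Si](C)(C)C(C)(C)C)C=C(C)C)ccc2ccc(=O)oc12 | intermediate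
24 | 7-{[(2R,3R)-3-[(2R)-2-hydroxy-4-methylpent-3-en-1-yl]-3-methyloxiran-2-yl]methoxy}-8-methoxy-2H-chromen-2-one | COc1c(OC[C@H]2O[C@]2(C)C[C@@H](O)C=C(C)C)ccc2ccc(=O)oc12 | target

Total step count: 14. Longest linear sequence: 11 steps (steps 1–4, 6–8, 11–14).

Steps most likely to fail

Step 12. The ring may open mainly with the pyranone rotating outward, and the ketene of that geometry, which cannot close, may be drained by dimerisation or by acylation of the product phenol faster than it reverts; closure onto the electron-poor pyranone may also be slow. The fallback gives up ring construction for this compound and sets out from epoxy alcohol 8: Mitsunobu etherification (PPh3, DIAD, THF, 0 °C) of commercial 7,8-dihydroxy-2H-chromen-2-one, whose 7-hydroxyl is the more acidic and less hindered, gives phenol 22 directly, where the route is rejoined; no compound outside the list is made (none F0).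

Step 7. The doubly O-metalated cyclobutene diol may undergo charge-accelerated ring opening before it is protonated, the hydride may attack an epoxide, or the transposition may run on with loss of the second alkoxy group. The fallback masks one carbonyl so that only a mono-alkoxide is ever formed and a single equivalent of 8 is needed. It sets out from 8 and commercial dimethyl squarate, which is reduced with LiAlH(OtBu)3 (THF, −78 °C) to 4-hydroxy-2,3-dimethoxycyclobut-2-en-1-one F1. Ionisation with trifluoroacetic anhydride and quenching with methanol gives the monoacetal 3,4,4-trimethoxycyclobut-2-en-1-one F2. Exchange of its vinylogous-ester methoxy group for the sodium alkoxide of 8 (NaH, THF, 0 °C) gives 3-(Q-oxy)-4,4-dimethoxycyclobut-2-en-1-one F3, whose only carbonyl is reduced with i-Bu2AlH (CH2Cl2, −78 °C) to 3-(Q-oxy)-4,4-dimethoxycyclobut-2-en-1-ol F4. Hydrolysis of the acetal on wet silica gel with oxalic acid returns hydroxy enone 14.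

Step 11. Transfer of the electron-poor pyranonyl group from tin may be slower than decomposition of the sensitive chloride 15, or may need a temperature at which the product already opens. The fallback is a Negishi coupling at or below room temperature, setting out from bromide 17: zinc insertion (Zn dust, LiCl, THF, rt) gives bromo(2-oxo-2H-pyran-5-yl)zinc F5, which is coupled with chloride 15 (Pd(PPh3)4, THF, 0 °C) to return cyclobutenone 19.

Further compounds
F0 | step 12 | none | none
F1 | step 7 | 4-hydroxy-2,3-dimethoxycyclobut-2-en-1-one | O=C1C(OC)=C(OC)C1O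
F2 | step 7 | 3,4,4-trimethoxycyclobut-2-en-1-one | O=C1C=C(OC)C1(OC)OC
F3 | step 7 | 3-(Q-oxy)-4,4-dimethoxycyclobut-2-en-1-one | O=C1C=C(OC[C@H]2O[C@]2(C)C[C@@H](O[Si](C)(C)C(C)(C)C)C=C(C)C)C1(OC)OC
F4 | step 7 | 3-(Q-oxy)-4,4-dimethoxycyclobut-2-en-1-ol | OC1C=C(OC[C@H]2O[C@]2(C)C[C@@H](O[Si](C)(C)C(C)(C)C)C=C(C)C)C1(OC)OC
F5 | step 11 | bromo(2-oxo-2H-pyran-5-yl)zinc | Br[Zn]c1ccc(=O)oc1
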